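left-handed substrate 1.0 mM; coupling partner 0.600 mM; free catalyst 6.8 µM; impurity 2.7 µM; right-handed substrate 1.0 mM

    coupling partner + catalyst intermediate B → free catalyst + right-handed product (k1 = 14000 M⁻¹ s⁻¹)
    free catalyst + right-handed substrate ⇌ catalyst intermediate B (K2 = 7200 M⁻¹, k2 = 1.5 × 10⁵ M⁻¹ s⁻¹)
    2 coupling partner → homo dimer (k3 = 110 M⁻¹ s⁻¹)
    free catalyst + impurity → spent catalyst (k4 = 1.4 × 10⁷ M⁻¹ s⁻¹)
    coupling partner + catalyst intermediate A → free catalyst + left-handed product (k5 = 29000 M⁻¹ s⁻¹)
    free catalyst + left-handed substrate ⇌ catalyst intermediate A (K6 = 31000 M⁻¹, k6 = 1.6 × 10⁵ M⁻¹ s⁻¹)

- free catalyst is single-handed; left-handed substrate and right-handed substrate are mirror images of each other, charged as a racemate, each of them at the stated concentration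
- a step written with two of one species runs at k times the square of its concentration and takes two of it each time
- charge of left-handed substrate (flask): 1.0 mM

1. apparent order in free catalyst when 10% of the left-handed substrate and right-handed substrate together are converted (percent change of the rate of making left-handed product for one percent more free catalyst charged)
2. apparent order in coupling partner when 10% of the left-handed substrate and right-handed substrate together are converted (percent change of the rate of making left-handed product for one percent more coupling partner charged)
3. factor on the rate of making left-handed product when 10% of the left-handed substrate and right-handed substrate together are converted if coupling partner is charged twice over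

A one-step world has one clock. This flask has several, so I turn the constants into times at the charged amounts and follow it by hand.

1. First instants. Per free catalyst, the two substrates bind at 9600 min⁻¹ and 9000 min⁻¹, faster than the impurity takes it at 2300 min⁻¹. Binding is reversible, however, and the impurity's step is not. With free catalyst at its binding-equilibrium share, I reckon the impurity lasts about 0.683 s. That leaves live catalyst L, charged catalyst minus impurity, at 4.10 µM.

2. Middle. Coupling partner is the limiting reagent, and two routes compete for it. If L sits as catalyst intermediate A, coupling has a clock of 8.41 s. Homo dimer's first half-life is 7.58 s. I carry their ratio, the race number N, the loss of coupling partner to homo dimer over its loss to product at the charge: 1.11. The two clocks stand close together at the start. With the form of the catalyst held fixed, the rate of homo dimer falls with the square of coupling partner and coupling with its first power, so coupling gains as the run proceeds.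

3. End. Integrating the two losses, the fraction of coupling partner reaching product is the natural log of one plus N, divided by N. That gives 0.673, or an estimated 0.404 mM of the two products together.

4. The moment asked. The two products together needed there are 0.333 of the coupling partner charged. By the same integration, 0.412 of the charge remains then, about 0.247 mM. Differentiating at fixed product, one percent more live catalyst leaves 0.503 percent more coupling partner at that conversion, since N falls as L rises. Rate carries both factors, and one percent more charged catalyst is 1.66 percent more L. My order in free catalyst is therefore 2.49.

5. Coupling partner. The same line gives an order of 1.68 and a doubling factor of 2.68. I take both as high: coupling removes catalyst intermediate A at 7.17 s⁻¹, faster than it releases substrate at 5.16 s⁻¹, so extra coupling partner thins that intermediate.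

The forecast gives 1.66, 1.18 and 2, holding that “the rate follows charged catalyst minus impurity”.

The simulation gives an order of 2.6 in free catalyst, 1.4 in coupling partner and a doubling factor of 2.14, with the conversion reached at 0.0984 min. In this flask, 37.8% of the coupling partner has gone into homo dimer by 2.50 min. Now take a second flask with twice the free catalyst and the same impurity. Its race number falls to 0.418, and the integrated balance puts the factor on the time to that conversion at 0.322. The run of that flask gives 0.307.

The rate constants were drawn at random within sensible limits; what happens was integrated by code.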